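**Assumptions (one line each)**
- The SMILES gives the absolute configuration and the (E,E)-diene exactly as drawn.
- Ring labels follow the SMILES: C1 = ring C(Me)=, C2 = ring =CH, C3 = quaternary C bearing the diene, C4 = quaternary C bearing CO2H, C5/C6 = ring-fusion CH (C5 next to C4), C7 = CHMe, C8=C9 = cyclopentene alkene (C9 bears Me).
- The relative stereochemistry is trans-fused at C5/C6, cis C3-side chain/CO2H, and C7-Me trans to the C6–C1 bond. My stereochemical predictions for the two Claisen steps and the Felkin addition are my own analysis, not literature results.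

**Retrosynthetic overview**
1. Target ⇐ diene by Julia–Kocienski olefination of the C3-aldehyde (masked as an acetal) ⇐ cyclopentene closed last by RCM (C5-isopropenyl + C7-propenyl) on a trans-1,2-disubstituted cyclohexene.
2. The cyclohexene with vicinal quaternary C3/C4 and C1=C2 comes from a ring-switching Ireland–Claisen (boat, bicyclo[2.2.2]-like TS) of the silyl ketene acetal of a 6-alkenyl-δ-lactone. That acetal is generated in situ by Cu-conjugate addition of isopropenyl, which sets C5 anti to C6.
3. The lactone comes from RCM of a methacrylate of a tertiary allylic alcohol ⇐ Felkin addition of an alkenylcerium to an α-chiral methyl ketone ⇐ chair Ireland–Claisen of (S)-pent-3-en-2-yl but-3-enoate, which sets C6/C7.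
4. Rings form in the order δ-lactone (RCM), cyclohexene (Claisen), cyclopentene (RCM). The only external chirality is one transfer hydrogenation.

---

**Step 1**
Reactants: 1 (E)-pent-3-en-2-one
Product: 2 (S,E)-pent-3-en-2-ol
Conditions: RuCl[(S,S)-TsDPEN](p-cymene) (1 mol%), iPrOH, KOH (cat.), 23 °C
Reagents that add atoms: none
Why: Noyori asymmetric transfer hydrogenation reduces C=O chemoselectively and sets the (S)-carbinol, the single source of absolute configuration (ee can be upgraded by lipase resolution if needed).

**Step 2**
Reactants: 2 (S,E)-pent-3-en-2-ol; 3 but-3-enoic acid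
Product: 4 (S,E)-pent-3-en-2-yl but-3-enoate
Conditions: EDC·HCl, DMAP (5 mol%), CH2Cl2, 0 °C
Reagents that add atoms: none
Why: Steglich esterification at O, so the carbinol configuration is untouched.

**Step 3**
Reactants: 4
Product: 5 (4E)-3-methyl-2-vinylhex-4-enoic acid (anti diastereomer; C2/C3 as in SMILES)
Conditions: LDA (2.2 equiv), THF, –78 °C; TBSCl (3 equiv), –78 → 23 °C; then 1 M HCl
Reagents that add atoms: none (TBS is lost on hydrolysis)
Why: Ireland–Claisen rearrangement through a chair TS, with E-alkene, methyl equatorial at the carbinol and the E(O)-silyl dienolate (LDA/THF, no HMPA), transfers the (S)-carbinol to C7, forms the E-propenyl group, and fixes C6/C7 anti.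

**Step 4**
Reactants: 5
Product: 6 (5E)-4-methyl-3-vinylhept-5-en-2-one
Conditions: MeLi (2.2 equiv), Et2O, 0 °C; quench with TMSCl, then pH 7 buffer (use crude, cold)
Reagents that add atoms: methyllithium, [Li]C (adds CH3)
Why: The second equivalent of MeLi adds to the lithium carboxylate to give the methyl ketone only at work-up, which avoids over-addition and limits epimerisation at C6.

**Step 5**
Reactants: 7 3,3-diethoxyprop-1-yne
Product: 8 (E)-3,3-diethoxy-1-iodo-2-methylprop-1-ene
Conditions: Me3Al, Cp2ZrCl2 (cat.), ClCH2CH2Cl, 0 → 23 °C; then I2, THF, –30 °C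
Reagents that add atoms: trimethylaluminium, C[Al](C)C (CH3); iodine, II (I)
Why: Negishi carboalumination is a syn-addition, so Me and I end up cis and the acetal trans to I, which gives the (E)-iodide required for the later Claisen (C3-Me cis to C1).

**Step 6**
Reactants: 8 (E)-iodide; 6 ketone
Product: 9 (2E,7E)-1,1-diethoxy-2,4,6-trimethyl-5-vinylnona-2,7-dien-4-ol (C4/C5/C6 as in SMILES)
Conditions: t-BuLi (2 equiv), Et2O, –78 °C; CeCl3 (1.5 equiv), THF, –78 °C; add 6, –78 °C
Reagents that add atoms: none
Why: Felkin–Anh 1,2-addition of the alkenylcerium (CeCl3 suppresses enolisation of the acidic α-CH) anti to the large sec-alkyl (C7) group sets the tertiary carbinol (future C1 stereocentre) relative to C6; the minor diastereomer is removed chromatographically.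

**Step 7**
Reactants: 9; 10 methacryloyl chloride
Product: 11 methacrylate ester of 9
Conditions: LiHMDS, THF, –78 °C; 10, –78 → 0 °C
Reagents that add atoms: none
Why: O-acylation of the lithium alkoxide retains the tertiary carbinol configuration.

**Step 8**
Reactants: 11
Product: 12 6-[(E)-3,3-diethoxy-2-methylprop-1-enyl]-3,6-dimethyl-5-[(E)-pent-3-en-2-yl]-5,6-dihydro-2H-pyran-2-one
Conditions: Hoveyda–Grubbs II (10 mol%), toluene (2 mM), 80 °C
Reagents that add atoms: none (ethylene is lost)
Why: Ring-closing metathesis between the methacrylate and the C5-vinyl group gives the α-methyl-α,β-unsaturated δ-lactone; the in-ring alkene is necessarily Z and no stereocentre is touched, while the trisubstituted alkenyl and the propenyl group are less reactive.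

**Step 9**
Reactants: 12 lactone; 13 isopropenylmagnesium bromide
Product: 14 2-(diethoxymethyl)-1,2,4-trimethyl-6-(prop-1-en-2-yl)-5-[(E)-pent-3-en-2-yl]cyclohex-3-ene-1-carboxylic acid (as in SMILES)
Conditions: 13 (3 equiv), CuBr·SMe2 (1.5 equiv), THF, –78 °C; TMSCl (4 equiv), Et3N, HMPA, –78 → 23 °C, then 50 °C; pH 4.5 buffer
Reagents that add atoms: none (isopropenyl comes from 13; TMS is lost on hydrolysis)
Why: Proposed new method: Cu-conjugate addition of isopropenyl to the lactone occurs anti to the adjacent C6 substituent (setting trans C5/C6), the lactone enolate is trapped as the cyclic silyl ketene acetal whose C=C geometry is locked by the ring, and the only [3,3] pathway is a boat-like bicyclo[2.2.2] Ireland–Claisen in which the alkenyl bridge bonds C3–C4 on the face of the departing C1–O bond, swapping O–C1 for C3–C4; the E-alkene (Me cis to C1) puts the CH(OEt)2 group syn to the ketene-acetal bridge, which fixes C3 and C4 as vicinal quaternary centres cis to each other (CO2H and side chain) and fixes C1=C2. The closest known chemistry is Ireland–Claisen rearrangement of lactone-derived silyl ketene acetals (boat-TS ring-switching) combined with tandem Cu-conjugate addition/ketene-acetal trapping, but this hindered vicinal-quaternary case is an extrapolation.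

**Step 10**
Reactants: 14
Product: 15 methyl ester of 14
Conditions: TMSCHN2, MeOH/PhMe (1:4), 0 → 23 °C
Reagents that add atoms: trimethylsilyldiazomethane, C[Si](C)(C)C=[N+]=[N-] (retains CH3)
Why: O-methylation of the hindered quaternary acid through the carboxylic O–H, leaving every stereocentre untouched.

**Step 11**
Reactants: 15
Product: 16 methyl 5-(diethoxymethyl)-1,3,4,5,7-pentamethyl-3a,4,5,7a-tetrahydro-1H-indene-4-carboxylate (as in SMILES)
Conditions: Hoveyda–Grubbs II (15 mol%), toluene (5 mM), 80–100 °C, N2 sparge
Reagents that add atoms: none (propene is lost)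
Why: RCM between the trans-diequatorial isopropenyl (C5) and propenyl (C7) side chain closes the trisubstituted cyclopentene C8=C9 and delivers the trans-fused hydrindene with C5/C6/C7 unchanged.

**Step 12**
Reactants: 16
Product: 17 methyl 5-formyl-1,3,4,5,7-pentamethyl-3a,4,5,7a-tetrahydro-1H-indene-4-carboxylate
Conditions: TsOH·H2O (0.2 equiv), acetone/H2O (9:1), 50 °C
Reagents that add atoms: water, O
Why: Acid-catalysed acetal hydrolysis unmasks the neopentyl aldehyde with no intermediate alcohol, so lactonisation onto the neighbouring ester is avoided.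

**Step 13**
Reactants: 18 (±)-(E)-4-phenylbut-3-en-2-ol; 19 1-phenyl-1H-tetrazole-5-thiol
Product: 20 5-{[(E)-4-phenylbut-3-en-2-yl]thio}-1-phenyl-1H-tetrazole
Conditions: PPh3, DIAD, THF, 0 °C
Reagents that add atoms: none
Why: Mitsunobu thioetherification; the stereocentre is irrelevant because it is destroyed on deprotonation.

**Step 14**
Reactants: 20
Product: 21 the corresponding PT-sulfone
Conditions: (NH4)6Mo7O24·4H2O (cat.), 30% H2O2, EtOH, 0 → 23 °C
Reagents that add atoms: hydrogen peroxide, OO (two O retained)
Why: Molybdate-catalysed sulfide oxidation to the sulfone leaves the styrenyl alkene intact.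

**Step 15**
Reactants: 17 aldehyde; 21 sulfone
Product: 22 methyl 1,3,4,5,7-pentamethyl-5-[(1E,3E)-2-methyl-4-phenylbuta-1,3-dienyl]-3a,4,5,7a-tetrahydro-1H-indene-4-carboxylate
Conditions: KHMDS (1.5 equiv), DME, –60 °C; add 17, –60 → 23 °C
Reagents that add atoms: none
Why: Julia–Kocienski olefination, with the styryl group ending up trans to the hindered quaternary carbon and the E-styryl alkene carried through unchanged.

**Step 16**
Reactants: 22
Product: 23 27-nor-zyggomphic acid B
Conditions: LiSPr (10 equiv), HMPA, THF, 23 → 50 °C; then pH 3 work-up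
Reagents that add atoms: none (CH3 is lost as MeSPr)
Why: SN2 demethylation occurs at the methyl carbon, so the hindered quaternary acyl centre and all stereocentres are unaffected.

---

**Compound list**
1 | (E)-pent-3-en-2-one | C/C=C/C(C)=O | starting material
2 | (S,E)-pent-3-en-2-ol | C[C@H](O)/C=C/C | intermediate
3 | but-3-enoic acid | C=CCC(=O)O | starting material
4 | (S,E)-pent-3-en-2-yl but-3-enoate | C=CCC(=O)O[C@@H](C)/C=C/C | intermediate
5 | (4E)-3-methyl-2-vinylhex-4-enoic acid (anti) | OC(=O)[C@H](C=C)[C@H](C)/C=C/C | intermediate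
6 | (5E)-4-methyl-3-vinylhept-5-en-2-one | CC(=O)[C@H](C=C)[C@H](C)/C=C/C | intermediate
7 | 3,3-diethoxyprop-1-yne | C#CC(OCC)OCC | starting material
8 | (E)-3,3-diethoxy-1-iodo-2-methylprop-1-ene | I/C=C(\C)C(OCC)OCC | intermediate
9 | (2E,7E)-1,1-diethoxy-2,4,6-trimethyl-5-vinylnona-2,7-dien-4-ol | C[C@@](O)(/C=C(\C)C(OCC)OCC)[C@H](C=C)[C@H](C)/C=C/C | intermediate
10 | methacryloyl chloride | C=C(C)C(=O)Cl | starting material
11 | methacrylate of 9 | C=C(C)C(=O)O[C@](C)(/C=C(\C)C(OCC)OCC)[C@H](C=C)[C@H](C)/C=C/C | intermediate
12 | unsaturated δ-lactone | CC1=C[C@H]([C@H](C)/C=C/C)[C@@](C)(/C=C(\C)C(OCC)OCC)OC1=O | intermediate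
13 | isopropenylmagnesium bromide | C=C(C)[Mg]Br | starting material
14 | cyclohexene acid from Claisen | CC1=C[C@](C)(C(OCC)OCC)[C@](C)(C(=O)O)[C@@H](C(C)=C)[C@@H]1[C@H](C)/C=C/C | intermediate
15 | methyl ester of 14 | CC1=C[C@](C)(C(OCC)OCC)[C@](C)(C(=O)OC)[C@@H](C(C)=C)[C@@H]1[C@H](C)/C=C/C | intermediate
16 | hydrindene acetal ester | CC1=C[C@](C)(C(OCC)OCC)[C@](C)(C(=O)OC)[C@H]2C(C)=C[C@@H](C)[C@H]12 | intermediate
17 | hydrindene aldehyde ester | CC1=C[C@](C)(C=O)[C@](C)(C(=O)OC)[C@H]2C(C)=C[C@@H](C)[C@H]12 | intermediate
18 | (±)-(E)-4-phenylbut-3-en-2-ol | CC(O)/C=C/c1ccccc1 | starting material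
19 | 1-phenyl-1H-tetrazole-5-thiol | Sc1nnnn1-c1ccccc1 | starting material
20 | PT-sulfide | CC(/C=C/c1ccccc1)Sc1nnnn1-c1ccccc1 | intermediate
21 | PT-sulfone | CC(/C=C/c1ccccc1)S(=O)(=O)c1nnnn1-c1ccccc1 | intermediate
22 | diene methyl ester | CC1=C[C@](C)(/C=C(C)/C=C/c2ccccc2)[C@](C)(C(=O)OC)[C@H]2C(C)=C[C@@H](C)[C@H]12 | intermediate
23 | 27-nor-zyggomphic acid B | CC1=C[C@](C)(/C=C(C)/C=C/c2ccccc2)[C@](C)(C(=O)O)[C@H]2C(C)=C[C@@H](C)[C@H]12 | target

**Totals:** 16 steps in total, with a longest linear sequence of 13 (Steps 1, 2, 3, 4, 6, 7, 8, 9, 10, 11, 12, 15, 16). Steps 5 and 13–14 are convergent side branches.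

**Three steps most likely to fail**
1. **Step 9 (conjugate addition / boat Ireland–Claisen).** The hindered vicinal-quaternary boat TS may lose out to ionisation or SN2' opening of the tertiary allylic lactone. Fallback: build C3–C4 by an acyclic chair Ireland–Claisen and close C1=C2 by RCM, or switch to a different ring-forming logic, an intramolecular Diels–Alder of a triene keto-ester.
2. **Step 11 (RCM).** Closing a trisubstituted, trans-fused cyclopentene next to two quaternary centres is very hindered. Fallback: cationic Pd–H cycloisomerisation of the 1,6-diene (Widenhoefer-type) to form the cyclopentene instead of metathesis.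
3. **Step 15 (Julia–Kocienski on the hindered aldehyde).** Fallback: two-step homologation, Wittig with Ph3P=C(Me)CHO to the (E)-enal, then HWE with diethyl benzylphosphonate to give the (E,E)-diene.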